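A small charge of left-handed substrate meets a larger charge of reagent, so while reagent stays near its charge, left-handed substrate should fall by a steady share per hour (pseudo-first-order). One time then describes it.

| setting | amber | midnight | spring | dawn | dusk |
|---|---|---|---|---|---|
| left-handed substrate | 0.075 M | 0.050 M | 0.050 M | 0.050 M | 0.050 M |
| right-handed substrate | 0.075 M | 0.050 M | 0.050 M | 0.050 M | 0.050 M |
| reagent | 0.15 M | 0.150 M | 0.150 M | 0.150 M | 0.150 M |
| temperature | 40 °C |  | 40 °C | 80 °C | 60 °C |
| remark | run made earlier | at 40 °C until 8.0 h, from then on at 80 °C |  |  |  |
| time |  | 12 h | 12 h | 12 h | 12 h |

amber run (percent of the left-handed substrate and right-handed substrate together charged)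

| time / h | left-handed product / % | left-handed substrate / % |
|---|---|---|
| 0.250 | 0.3 | 48.5 |
| 0.667 | 1.1 | 48.2 |
| 1.50 | 3.8 | 47.0 |
| 4.00 | 9.0 | 40.9 |

(each reading ± 0.5 percentage points)

- reagent is single-handed; left-handed substrate and right-handed substrate are mirror images of each other, charged as a racemate, each of them at the stated concentration
- what was read earlier has a scatter of 0.5 percentage points, one standard deviation
- what may be going on: reagent + left-handed substrate -> left-handed product; reagent + right-handed substrate -> right-handed product; left-handed substrate <-> right-handed substrate; 2 reagent -> self-condensation product; reagent -> decomposition product; left-handed product <-> right-handed product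
- the earlier runs do not show what temperature does; that part of a forecast is a guess
- the handed part of reagent does not stay in what it makes, so the products of the two hands are mirror images too

1. the flask with the highest amount of left-handed product, in percent of the left-handed substrate and right-handed substrate together charged ("all alike" if they lie within 1.5 percentage points) (midnight / spring / dawn / dusk / all alike)
2. final left-handed product, as a percentage of the left-handed substrate and right-handed substrate together charged, in midnight
3. final left-handed product, as a percentage of the left-handed substrate and right-handed substrate together charged, in spring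
4. final left-handed product, as a percentage of the left-handed substrate and right-handed substrate together charged, in dawn
5. final left-handed product, as a percentage of the left-handed substrate and right-handed substrate together charged, in dusk

Amber starts with left-handed substrate at 0.5 of the two substrates together. We read its rate at 4.00 h in two ways, from different columns.

From the fall of left-handed substrate: ln(0.5 / 40.9 %) / 4.00 h = 0.0502 h⁻¹

From the rise of left-handed product: ln(1 / (1 − 9.0 % / 0.5)) / 4.00 h = 0.0496 h⁻¹

They agree. At 1.50 h the same two sums part, giving 0.0413 h⁻¹ and 0.0527 h⁻¹. The early pair is the one that cheats, because its fall of 3 percentage points is smaller than the 9.1 points at the later reading, with the same scatter of 0.5 points. So we trust the later pair.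

The reciprocal of their mean rate, at this reagent charge, is the capture time 20.0 h. It carries to spring, whose reagent charge is the same and whose temperature is the same. Spring runs for 12 h, less than the capture time.

Fraction of left-handed substrate left: exp(−12 h / 20.0 h) = 54.9 %

Taken from it, as a fraction of both substrates: 0.5 × (1 − 54.9 %) = 22.5 %

The forecast names dawn and gives midnight 35 %, spring 20 %, dawn 39 % and dusk 34 %. On heating it says: “Temperature is a guess”. Our 22.5 % holds the rate steady and counts what is taken as left-handed product, and the forecast's spring figure is lower, by 2.5 points.

Dawn holds the most left-handed product, 46.0 %, which is 7 points above the forecast. Midnight gives 38.6 %, dusk 33.5 % and spring 19.8 %.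

    reagent + left-handed substrate → left-handed product (k = 1.80 M⁻¹ h⁻¹, Ea = 72.0 kJ mol⁻¹)
    reagent + right-handed substrate → right-handed product (k = 0.230 M⁻¹ h⁻¹, Ea = 90.0 kJ mol⁻¹)
    left-handed substrate ⇌ right-handed substrate (k = 0.0570 h⁻¹, Ea = 120 kJ mol⁻¹)
    2 reagent → self-condensation product (k = 0.0800 M⁻¹ h⁻¹, Ea = 77.0 kJ mol⁻¹)
    reagent → decomposition product (k = 6.90 × 10⁻⁴ h⁻¹, Ea = 129 kJ mol⁻¹)
    left-handed product ⇌ right-handed product (k = 0.130 h⁻¹, Ea = 104 kJ mol⁻¹)
    (constants at 60 °C)

Spring stayed at 40 °C with reagent at 80.4 % of its own charge at 12.0 h, and left-handed substrate stood at 29.2 % against the 27.5 % that the capture time gives, with left-handed product at 19.8 % and right-handed product at 3.64 %. Midnight, kept at 40 °C until 8.0 h, held left-handed substrate at 34.4 % against 33.5 % by the same reckoning, and after the change to 80 °C left-handed substrate in midnight fell to 10.6 % at 12.0 h while right-handed product rose from 2.26 % to 36.9 %.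

The readings were computed from invented constants; scatter was added.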